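**Retrosynthetic overview**
- The strategy rests on the fully substituted central benzene ring: oxygens on C1, C2, C4 and C5, 4-hydroxyphenyl groups on C3 and C6. Its four oxygens are symmetry-equivalent, yet one stays free and three carry the (2Z,4S,5S)-4,5-epoxyhex-2-enoyl group.
- Last cuts: global desilylation, then three identical aryl ester bonds, back to a central-ring triol mono-silyl ether and one epoxy-enoate salt. The salt is traced to L-rhamnal: C4/C5 become the epoxide and the ring-locked cis alkene becomes the Z-enoate.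
- The central ring is cut into a four-carbon squarate piece (C-O, C-Ar, C-O, C-O) and a two-carbon aryl enol ether piece (C-Ar, C-O). It is made by thermal ring expansion of a 4-alkenyl-4-silyloxycyclobutenone, which gives each oxygen its own label (H, TBS, Bn, Bn).
- Ring order: the outer benzene rings and the cyclobutene are bought; the epoxide is closed in the side-chain branch as the pyranone ring is opened; the central benzene ring is formed in step 8; the three esters follow.

Key step: step 8

Remark on the chemistry (assumption): vinyl bromide 13 is drawn as its Z isomer (Br cis to OBn); any E isomer is carried along because step 8 erases this geometry. The arene-branch centres in 5, 12, 15, 16 and 18 are racemic and are destroyed before any chiral fragment is attached. Where a step builds in more than one equivalent of a component (steps 1 and 14), the line "Reagents that add atoms" shows the full number of formula units.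

**Step 1**
Reactants: 1 squaric acid
Product: 2 dibenzyl squarate (3,4-bis(benzyloxy)cyclobut-3-ene-1,2-dione)
Conditions: BnOH (2.2 equiv), toluene, reflux, Dean-Stark
Reagents that add atoms: benzyl alcohol (two equivalents are built in, written as two formula units), OCc1ccccc1.OCc1ccccc1
Why: Squaric acid is acidic enough to catalyse its own vinylogous Fischer esterification, and azeotropic removal of water drives both hydroxyls to the benzyl ester.

**Step 2**
Reactants: 2 dibenzyl squarate; 3 (4-bromophenoxy)(tert-butyl)dimethylsilane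
Product: 5 2,3-bis(benzyloxy)-4-hydroxy-4-[4-(tert-butyldimethylsilyloxy)phenyl]cyclobut-2-en-1-one (racemic), via 4-(tert-butyldimethylsilyloxy)phenyllithium 4 (not isolated)
Conditions: 3, n-BuLi (1.0 equiv), THF, -78 °C; then 2 in THF, -78 °C; sat. aq NH4Cl
Reagents that add atoms: none
Why: Bromine-lithium exchange gives the aryllithium, which adds 1,2 to one of the two equivalent carbonyls of the squarate ester at low temperature; the new carbinol centre is racemic and disappears in step 3.

**Step 3**
Reactants: 5 2,3-bis(benzyloxy)-4-hydroxy-4-[4-(tert-butyldimethylsilyloxy)phenyl]cyclobut-2-en-1-one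
Product: 6 3-(benzyloxy)-4-[4-(tert-butyldimethylsilyloxy)phenyl]cyclobut-3-ene-1,2-dione
Conditions: conc. HCl (cat.), CH2Cl2, 0 °C to rt, short contact
Reagents that add atoms: none
Why: Acid ionises the tertiary allylic hydroxyl to a cyclobutenyl cation held as an oxocarbenium ion at the distal benzyloxy carbon, the water that left returns there and benzyl alcohol is expelled (the standard squarate-adduct to semisquarate transposition), a brief exposure that the aryl silyl ether should tolerate.

**Step 4**
Reactants: 7 benzyl chloromethyl ether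
Product: 8 (benzyloxymethyl)triphenylphosphonium chloride
Conditions: PPh3, toluene, rt to 50 °C, salt filtered
Reagents that add atoms: triphenylphosphine, c1ccc(P(c2ccccc2)c2ccccc2)cc1
Why: SN2 alkylation of the phosphine by the reactive alpha-chloro ether gives the Wittig salt.

**Step 5**
Reactants: 8 (benzyloxymethyl)triphenylphosphonium chloride; 9 4-(tert-butyldimethylsilyloxy)benzaldehyde
Product: 11 {4-[2-(benzyloxy)ethenyl]phenoxy}(tert-butyl)dimethylsilane (E/Z mixture), via (benzyloxymethylene)triphenylphosphorane 10 (not isolated)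
Conditions: NaHMDS, THF, -78 to 0 °C; then 9, 0 °C to rt
Reagents that add atoms: none
Why: A non-nucleophilic amide base (which spares the aryl silyl ether) forms the alkoxymethylene ylide, and Wittig olefination of the non-enolisable aldehyde gives the enol ether; both alkene isomers converge in step 6.

**Step 6**
Reactants: 11 {4-[2-(benzyloxy)ethenyl]phenoxy}(tert-butyl)dimethylsilane
Product: 13 (Z)-{4-[2-(benzyloxy)-1-bromoethenyl]phenoxy}(tert-butyl)dimethylsilane, via vicinal dibromide 12 (not isolated)
Conditions: Br2 (1.0 equiv), CH2Cl2, -78 °C; then Et3N (3 equiv), -78 °C to rt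
Reagents that add atoms: bromine, BrBr
Why: Bromine adds across the electron-rich enol ether, and the amine removes HBr through ionisation of the alpha-bromo ether and loss of the benzylic proton (the established bromination-dehydrobromination route to beta-bromo enol ethers), which leaves bromine on the aryl-bearing carbon.

**Step 7**
Reactants: 13 (Z)-{4-[2-(benzyloxy)-1-bromoethenyl]phenoxy}(tert-butyl)dimethylsilane; 6 3-(benzyloxy)-4-[4-(tert-butyldimethylsilyloxy)phenyl]cyclobut-3-ene-1,2-dione
Product: 16 3-(benzyloxy)-4-{(Z)-2-(benzyloxy)-1-[4-(tert-butyldimethylsilyloxy)phenyl]ethenyl}-4-(tert-butyldimethylsilyloxy)-2-[4-(tert-butyldimethylsilyloxy)phenyl]cyclobut-2-en-1-one (racemic), via vinyllithium 14 (not isolated), via lithium alkoxide 15 (not isolated)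
Conditions: 13, t-BuLi (2.0 equiv), THF, -78 °C; then 6 in THF, -78 °C; then TBSOTf, -78 to 0 °C
Reagents that add atoms: tert-butyldimethylsilyl trifluoromethanesulfonate, CC(C)(C)[Si](C)(C)OS(=O)(=O)C(F)(F)F
Why: Bromine-lithium exchange with retention gives the alpha-aryl-beta-alkoxyvinyllithium, which adds 1,2 to the more electrophilic carbonyl of 6 (the one next to C-OBn, the other being a vinylogous ester), and the tertiary lithium alkoxide is silylated at oxygen by the triflate; the racemic carbinol centre is destroyed in step 8.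

**Step 8**
Reactants: 16 the 4-alkenyl-4-silyloxycyclobutenone
Product: 19 2,5-bis(benzyloxy)-4-(tert-butyldimethylsilyloxy)-3,6-bis[4-(tert-butyldimethylsilyloxy)phenyl]phenol, via dienylketene 17 (not isolated), via cyclohexadienone 18 (not isolated)
Conditions: degassed toluene, 110 °C, Ar
Reagents that add atoms: none
Why: Heating opens the strained cyclobutenone by conrotatory 4-pi electrocyclic cleavage of the C1-C4 bond to dienylketene 17; its ketene carbon then bonds to the CH(OBn) terminus of the enol ether in a thermal disrotatory 6-pi electrocyclisation, closing the six-membered carbocycle (four carbons from the squarate, two from the enol ether) as cyclohexadienone 18, and a proton shift from the sp3 CH(OBn) carbon to oxygen aromatises it to phenol 19. The closest known reaction type is the thermal ring expansion of 4-alkenyl-4-oxycyclobutenones to hydroquinone monoethers (Moore-type benzannulation). No stereocentre is created that survives: the carbinol centre of 16 and the transient sp3 centre of 18 both become aromatic carbons, and the enol ether geometry is lost with them. The selectivity required is inward rotation of the alkenyl arm so that it lies cis to the ketene; the 4-silyloxy donor prefers outward rotation (torquoselectivity) and so forces the alkenyl group inward. The O, Ar, O, O, Ar, O order was fixed by the site of addition in step 7, and the ketene oxygen emerges as the only free hydroxyl, the carbinol oxygen as the silyl ether and the other two oxygens as benzyl ethers.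

**Step 9**
Reactants: 19 the mono-phenol bis-benzyl ether
Product: 20 5-(tert-butyldimethylsilyloxy)-3,6-bis[4-(tert-butyldimethylsilyloxy)phenyl]benzene-1,2,4-triol
Conditions: H2 (1 atm), 10% Pd/C, degassed EtOAc, rt; filtered under Ar and used at once
Reagents that add atoms: none
Why: Catalytic hydrogenolysis cleaves both benzyl aryl ethers and leaves aryl silyl ethers and arenes alone, and because the four central oxygens are symmetry-equivalent any silyl shift in the triol is degenerate.

**Step 10**
Reactants: 21 3,4-di-O-acetyl-L-rhamnal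
Product: 22 (5R,6S)-5-acetoxy-6-methyl-5,6-dihydro-2H-pyran-2-one
Conditions: mCPBA, BF3·OEt2 (0.2 equiv), CH2Cl2, -20 °C
Reagents that add atoms: 3-chloroperoxybenzoic acid, O=C(OO)c1cccc(Cl)c1
Why: BF3 ionises the allylic C3 acetate (Ferrier-type allyloxocarbenium ion), the peracid adds at C1 and the peroxy acetal fragments to the 2,3-unsaturated delta-lactone (Lewis acid promoted peroxidation of glycal esters), with the C4 and C5 centres untouched.

**Step 11**
Reactants: 22 (5R,6S)-5-acetoxy-6-methyl-5,6-dihydro-2H-pyran-2-one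
Product: 23 (5R,6S)-5-hydroxy-6-methyl-5,6-dihydro-2H-pyran-2-one
Conditions: immobilised Candida antarctica lipase B, n-BuOH (5 equiv), MTBE, 30 °C
Reagents that add atoms: none
Why: Lipase-catalysed transesterification to butanol removes the secondary acetate at neutral pH, which avoids the base-induced ring contraction of the hydroxy lactone to a butenolide; no stereocentre is touched.

**Step 12**
Reactants: 23 (5R,6S)-5-hydroxy-6-methyl-5,6-dihydro-2H-pyran-2-one
Product: 24 (5R,6S)-5-(methanesulfonyloxy)-6-methyl-5,6-dihydro-2H-pyran-2-one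
Conditions: MsCl, pyridine, 0 °C
Reagents that add atoms: methanesulfonyl chloride, CS(=O)(=O)Cl
Why: O-sulfonylation of the secondary alcohol proceeds with retention at carbon and installs the leaving group for the epoxide closure.

**Step 13**
Reactants: 24 (5R,6S)-5-(methanesulfonyloxy)-6-methyl-5,6-dihydro-2H-pyran-2-one
Product: 26 lithium (2Z,4S,5S)-4,5-epoxyhex-2-enoate, via hydroxy-mesylate carboxylate 25 (not isolated)
Conditions: LiOH (2.0 equiv), THF/H2O, 0 °C; freeze-dried, salt used together with the co-formed LiOMs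
Reagents that add atoms: lithium hydroxide, [Li+].[OH-]
Why: Hydroxide saponifies the unsaturated delta-lactone and the freed C5 alkoxide displaces the neighbouring C4 mesylate by intramolecular SN2 (3-exo-tet) with inversion, turning the (4R,5S) erythro pair into the trans (4S,5S) epoxide while the ring-derived cis alkene stays Z.

**Step 14**
Reactants: 26 lithium (2Z,4S,5S)-4,5-epoxyhex-2-enoate (three equivalents enter the product); 20 the central-ring triol
Product: 28 5-(tert-butyldimethylsilyloxy)-3,6-bis[4-(tert-butyldimethylsilyloxy)phenyl]benzene-1,2,4-triyl tris[(2Z,4S,5S)-4,5-epoxyhex-2-enoate], via mixed anhydride 27 (not isolated)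
Conditions: 26 (3.6 equiv), 2,4,6-trichlorobenzoyl chloride (3.6 equiv), THF, 0 °C; then 20, Et3N, DMAP (0.3 equiv), degassed toluene, -10 to 0 °C, Ar
Reagents that add atoms: lithium (2Z,4S,5S)-4,5-epoxyhex-2-enoate (the second and third equivalents of 26, written as two formula units), C[C@@H]1O[C@H]1/C=C\C(=O)[O-].[Li+].C[C@@H]1O[C@H]1/C=C\C(=O)[O-].[Li+]
Why: Yamaguchi esterification: each carboxylate forms the mixed anhydride, DMAP transfers the less hindered epoxy-enoyl group to each of the three phenols so that three equivalents of 26 are consumed per triol, and low temperature with little DMAP limits Z to E isomerisation; the epoxide centres are remote from the reacting carbonyl.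

**Step 15**
Reactants: 28 the tris-ester tris-silyl ether
Product: 29 5-hydroxy-3,6-bis(4-hydroxyphenyl)benzene-1,2,4-triyl tris[(2Z,4S,5S)-4,5-epoxyhex-2-enoate] (CNP0278429.1)
Conditions: TBAF (3.5 equiv), AcOH (4.5 equiv), THF, 0 °C
Reagents that add atoms: none
Why: Fluoride cleaves aryl silyl ethers much faster than it attacks aryl esters, and acetic acid keeps the freed phenoxides protonated so that acyl transfer and epoxide opening are suppressed; any acyl shift among the four equivalent central oxygens is degenerate.

**Compound list**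
1 | squaric acid | O=C1C(O)=C(O)C1=O | starting material
2 | dibenzyl squarate | O=C1C(OCc2ccccc2)=C(OCc2ccccc2)C1=O | intermediate
3 | (4-bromophenoxy)(tert-butyl)dimethylsilane | CC(C)(C)[Si](C)(C)Oc1ccc(Br)cc1 | starting material
4 | 4-(tert-butyldimethylsilyloxy)phenyllithium | [Li]c1ccc(O[Si](C)(C)C(C)(C)C)cc1 | intermediate
5 | 2,3-bis(benzyloxy)-4-hydroxy-4-[4-(tert-butyldimethylsilyloxy)phenyl]cyclobut-2-en-1-one (racemic) | O=C1C(OCc2ccccc2)=C(OCc2ccccc2)C1(O)c1ccc(O[Si](C)(C)C(C)(C)C)cc1 | intermediate
6 | 3-(benzyloxy)-4-[4-(tert-butyldimethylsilyloxy)phenyl]cyclobut-3-ene-1,2-dione | O=C1C(=O)C(c2ccc(O[Si](C)(C)C(C)(C)C)cc2)=C1OCc1ccccc1 | intermediate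
7 | benzyl chloromethyl ether | ClCOCc1ccccc1 | starting material
8 | (benzyloxymethyl)triphenylphosphonium chloride | [Cl-].c1ccc([P+](COCc2ccccc2)(c2ccccc2)c2ccccc2)cc1 | intermediate
9 | 4-(tert-butyldimethylsilyloxy)benzaldehyde | CC(C)(C)[Si](C)(C)Oc1ccc(C=O)cc1 | starting material
10 | (benzyloxymethylene)triphenylphosphorane | c1ccc(P(=COCc2ccccc2)(c2ccccc2)c2ccccc2)cc1 | intermediate
11 | {4-[2-(benzyloxy)ethenyl]phenoxy}(tert-butyl)dimethylsilane (E/Z mixture) | CC(C)(C)[Si](C)(C)Oc1ccc(C=COCc2ccccc2)cc1 | intermediate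
12 | {4-[2-(benzyloxy)-1,2-dibromoethyl]phenoxy}(tert-butyl)dimethylsilane (diastereomer mixture) | CC(C)(C)[Si](C)(C)Oc1ccc(C(Br)C(Br)OCc2ccccc2)cc1 | intermediate
13 | (Z)-{4-[2-(benzyloxy)-1-bromoethenyl]phenoxy}(tert-butyl)dimethylsilane (Br cis to OBn) | Br/C(=C\OCc1ccccc1)c1ccc(O[Si](C)(C)C(C)(C)C)cc1 | intermediate
14 | 2-(benzyloxy)-1-[4-(tert-butyldimethylsilyloxy)phenyl]ethenyllithium (Li cis to OBn) | [Li]/C(=C\OCc1ccccc1)c1ccc(O[Si](C)(C)C(C)(C)C)cc1 | intermediate
15 | lithium alkoxide of the 4-alkenyl-4-hydroxy-3-benzyloxy-2-arylcyclobutenone (racemic) | [Li+].[O-]C1(/C(=C\OCc2ccccc2)c2ccc(O[Si](C)(C)C(C)(C)C)cc2)C(=O)C(c2ccc(O[Si](C)(C)C(C)(C)C)cc2)=C1OCc1ccccc1 | intermediate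
16 | 3-(benzyloxy)-4-{(Z)-2-(benzyloxy)-1-[4-(tert-butyldimethylsilyloxy)phenyl]ethenyl}-4-(tert-butyldimethylsilyloxy)-2-[4-(tert-butyldimethylsilyloxy)phenyl]cyclobut-2-en-1-one (racemic) | O=C1C(c2ccc(O[Si](C)(C)C(C)(C)C)cc2)=C(OCc2ccccc2)C1(O[Si](C)(C)C(C)(C)C)/C(=C\OCc1ccccc1)c1ccc(O[Si](C)(C)C(C)(C)C)cc1 | intermediate
17 | dienylketene: 2,5-diaryl-3,6-bis(benzyloxy)-4-(tert-butyldimethylsilyloxy)hexa-1,3,5-trien-1-one, alkenyl arm cis to the ketene | O=C=C(c1ccc(O[Si](C)(C)C(C)(C)C)cc1)/C(OCc1ccccc1)=C(O[Si](C)(C)C(C)(C)C)\C(=C/OCc1ccccc1)c1ccc(O[Si](C)(C)C(C)(C)C)cc1 | intermediate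
18 | 2,5-diaryl-3,6-bis(benzyloxy)-4-(tert-butyldimethylsilyloxy)cyclohexa-2,4-dien-1-one (racemic at C6) | O=C1C(c2ccc(O[Si](C)(C)C(C)(C)C)cc2)=C(OCc2ccccc2)C(O[Si](C)(C)C(C)(C)C)=C(c2ccc(O[Si](C)(C)C(C)(C)C)cc2)C1OCc1ccccc1 | intermediate
19 | 2,5-bis(benzyloxy)-4-(tert-butyldimethylsilyloxy)-3,6-bis[4-(tert-butyldimethylsilyloxy)phenyl]phenol | Oc1c(-c2ccc(O[Si](C)(C)C(C)(C)C)cc2)c(OCc2ccccc2)c(O[Si](C)(C)C(C)(C)C)c(-c2ccc(O[Si](C)(C)C(C)(C)C)cc2)c1OCc1ccccc1 | intermediate
20 | 5-(tert-butyldimethylsilyloxy)-3,6-bis[4-(tert-butyldimethylsilyloxy)phenyl]benzene-1,2,4-triol | Oc1c(-c2ccc(O[Si](C)(C)C(C)(C)C)cc2)c(O)c(O[Si](C)(C)C(C)(C)C)c(-c2ccc(O[Si](C)(C)C(C)(C)C)cc2)c1O | intermediate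
21 | 3,4-di-O-acetyl-L-rhamnal, (2S,3S,4S)-2-methyl-3,4-dihydro-2H-pyran-3,4-diyl diacetate | C[C@@H]1OC=C[C@H](OC(C)=O)[C@H]1OC(C)=O | starting material
22 | (5R,6S)-5-acetoxy-6-methyl-5,6-dihydro-2H-pyran-2-one | C[C@@H]1OC(=O)C=C[C@H]1OC(C)=O | intermediate
23 | (5R,6S)-5-hydroxy-6-methyl-5,6-dihydro-2H-pyran-2-one | C[C@@H]1OC(=O)C=C[C@H]1O | intermediate
24 | (5R,6S)-5-(methanesulfonyloxy)-6-methyl-5,6-dihydro-2H-pyran-2-one | C[C@@H]1OC(=O)C=C[C@H]1OS(C)(=O)=O | intermediate
25 | lithium (2Z,4R,5S)-5-hydroxy-4-(methanesulfonyloxy)hex-2-enoate | [Li+].C[C@H](O)[C@H](OS(C)(=O)=O)/C=C\C(=O)[O-] | intermediate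
26 | lithium (2Z,4S,5S)-4,5-epoxyhex-2-enoate, i.e. (2Z)-3-[(2S,3S)-3-methyloxiran-2-yl]prop-2-enoate | [Li+].C[C@@H]1O[C@H]1/C=C\C(=O)[O-] | intermediate
27 | (2Z,4S,5S)-4,5-epoxyhex-2-enoic 2,4,6-trichlorobenzoic anhydride | C[C@@H]1O[C@H]1/C=C\C(=O)OC(=O)c1c(Cl)cc(Cl)cc1Cl | intermediate
28 | 5-(tert-butyldimethylsilyloxy)-3,6-bis[4-(tert-butyldimethylsilyloxy)phenyl]benzene-1,2,4-triyl tris[(2Z,4S,5S)-4,5-epoxyhex-2-enoate] | C[C@@H]1O[C@H]1/C=C\C(=O)Oc1c(OC(=O)/C=C\[C@@H]2O[C@H]2C)c(-c2ccc(O[Si](C)(C)C(C)(C)C)cc2)c(OC(=O)/C=C\[C@@H]2O[C@H]2C)c(O[Si](C)(C)C(C)(C)C)c1-c1ccc(O[Si](C)(C)C(C)(C)C)cc1 | intermediate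
29 | 5-hydroxy-3,6-bis(4-hydroxyphenyl)benzene-1,2,4-triyl tris[(2Z,4S,5S)-4,5-epoxyhex-2-enoate] (CNP0278429.1) | C[C@@H]1O[C@H]1/C=C\C(=O)Oc1c(OC(=O)/C=C\[C@@H]2O[C@H]2C)c(-c2ccc(O)cc2)c(OC(=O)/C=C\[C@@H]2O[C@H]2C)c(O)c1-c1ccc(O)cc1 | target

**Totals**
Total step count: 15.
Longest linear sequence: 8 steps (steps 1, 2, 3, 7, 8, 9, 14, 15; the enol ether branch 4, 5, 6, 7, 8, 9, 14, 15 is equally long).

**Steps most likely to fail**

1. Step 14 (threefold esterification). The acylation may stop short of three esters at the crowded phenols. The Z-enoate may isomerise to E through reversible conjugate addition of the nucleophilic catalyst to the activated acyl species. The electron-rich triol may be oxidised to a quinone before it is acylated. Fallback: the acyl donor is made and checked as a separate, isolable active ester and the coupling is run without an acylpyridinium intermediate. It sets out from 26, which with pentafluorophenyl trifluoroacetate in DMF at 0 °C should give pentafluorophenyl (2Z,4S,5S)-4,5-epoxyhex-2-enoate F1, purified quickly on silica and checked for alkene geometry. Triol 20 is then acylated with F1 (3.5 equiv) and i-Pr2NEt in degassed DMF at 0 °C to rt, a phenoxide transesterification driven by the acidity of pentafluorophenol. The sequence comes back to the route at 28.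

2. Step 13 (lactone opening and epoxide closure). Once the lactone is opened, the carboxylate instead of the C5 alkoxide may displace the mesylate or open the new epoxide to a butenolide, and hydroxide may add to the enoate in conjugate fashion. Fallback: the carboxylate is kept out of the ring-closing event. It sets out from 24, which with K2CO3 in dry methanol at -10 °C is opened by methoxide; the C5 alkoxide closes the epoxide with the same inversion to give methyl (2Z,4S,5S)-4,5-epoxyhex-2-enoate F2, a neutral ester that can be purified. Saponification with one equivalent of LiOH in THF/water at 0 °C and freeze-drying comes back to the route at 26.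

3. Step 7 (vinyllithium addition and in-flask silylation). Silylation of the crowded tertiary lithium alkoxide may be incomplete, the beta-alkoxyvinyllithium may lose lithium benzyloxide before it adds, and excess triflate may attack the solvent. Fallback: the oxygen is tagged after ring expansion, using the symmetry of the product. It sets out from 6 and 13: the same exchange and addition (14, 15) are quenched cold with aqueous NH4Cl to give the free 4-alkenyl-4-hydroxy-3-benzyloxy-2-arylcyclobutenone F3. Heating F3 in degassed toluene (the hydroxyl also rotates outward) should give 2,5-bis(benzyloxy)-3,6-bis[4-(tert-butyldimethylsilyloxy)phenyl]benzene-1,4-diol F4, whose two hydroxyls are equivalent. Silylation with one equivalent of TBSCl and imidazole in DMF can then give only one mono-silyl ether; bis-silyl ether and unreacted diol are separated and recycled. The sequence comes back to the route at 19.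

**Further compounds**
F1 | step 14 | pentafluorophenyl (2Z,4S,5S)-4,5-epoxyhex-2-enoate | C[C@@H]1O[C@H]1/C=C\C(=O)Oc1c(F)c(F)c(F)c(F)c1F
F2 | step 13 | methyl (2Z,4S,5S)-4,5-epoxyhex-2-enoate | C[C@@H]1O[C@H]1/C=C\C(=O)OC
F3 | step 7 | 3-(benzyloxy)-4-{(Z)-2-(benzyloxy)-1-[4-(tert-butyldimethylsilyloxy)phenyl]ethenyl}-4-hydroxy-2-[4-(tert-butyldimethylsilyloxy)phenyl]cyclobut-2-en-1-one (racemic) | O=C1C(c2ccc(O[Si](C)(C)C(C)(C)C)cc2)=C(OCc2ccccc2)C1(O)/C(=C\OCc1ccccc1)c1ccc(O[Si](C)(C)C(C)(C)C)cc1
F4 | step 7 | 2,5-bis(benzyloxy)-3,6-bis[4-(tert-butyldimethylsilyloxy)phenyl]benzene-1,4-diol | Oc1c(-c2ccc(O[Si](C)(C)C(C)(C)C)cc2)c(OCc2ccccc2)c(O)c(-c2ccc(O[Si](C)(C)C(C)(C)C)cc2)c1OCc1ccccc1
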